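**Plan**

1. Retrosynthesis: the six benzyl ethers come off last; C3 is traced back to its cis epimer and the C4 ketone to a silyl-protected carbinol; then the ring D–vinyl bond of the enone is cut (Heck), then O1–C8a of ring C (aryl ether), then C4–C4a (aryl Grignard plus aldehyde), and finally C2–C3 (auxiliary aldol).
2. Forward: rings A, B, D and E are bought as benzenoid building blocks; the C2–C3–C4 chain grows from the ring D acetic acid (aldol with the ring B aldehyde, then addition of ring A at C4); ring C is the only ring that is made, closed by O1–C8a; the enone arm with ring E is attached afterwards.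
3. Enabling feature: C3 (enolisable, alpha to C4=O) and C2 (its O1–C2 bond opens by retro-oxa-Michael reaction) are fragile only while C4 is a ketone, so ring C is closed at O1–C8a on the ring A bromide while C4 is still an O-silyl carbinol and base cannot touch C2.
4. Stereochemistry: C2 (R) is set by an Evans aldol with (R)-4-benzyloxazolidinone and kept with retention because its C–O bond is never broken; C4 is a throwaway epimer mixture; C3 (S) is set last under thermodynamic control (2,3-trans chromanone); the E alkene comes from the Heck reaction.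

Key step: step 11

Labels: flavanone numbering is used throughout (O1, C2, C3, C4, C4a to C8a); ring A = benzo ring, ring B = aryl on C2, ring C = pyranone ring, ring D = aryl on C3, ring E = resorcinol ring of the enone.
Assumption: the C4 carbinol is carried as a mixture of epimers (erased in step 16) and any loss of configuration at C3 after step 7 is tolerated (C3 is reset in step 17); compounds 16 to 25 are drawn with C3 as set in step 3.
Assumption: arene 12 is taken as purchasable (otherwise one O-benzylation of 5-bromoresorcinol); ring A carries bromine as the leaving group because an ortho-bromoarylmagnesium reagent lives long enough to be added to an aldehyde.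

**Route**

Step 1
Reactants: 1 (5-bromo-2-hydroxyphenyl)acetic acid
Product: 3 [2-(benzyloxy)-5-bromophenyl]acetic acid, via benzyl ester 2 (not isolated)
Conditions: BnBr, K2CO3, DMF, 60 °C; then NaOH, THF/MeOH/H2O, 50 °C; HCl work-up
Reagents that add atoms: benzyl bromide BrCc1ccccc1
Why: Williamson O-alkylation benzylates phenol and carboxylate alike, and saponification of the benzyl ester then frees the acid while the aryl benzyl ether stays.

Step 2
Reactants: 3 [2-(benzyloxy)-5-bromophenyl]acetic acid; 4 (4R)-4-benzyl-1,3-oxazolidin-2-one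
Product: 6 (4R)-4-benzyl-3-{[2-(benzyloxy)-5-bromophenyl]acetyl}-1,3-oxazolidin-2-one, via pivalic mixed anhydride 5 (not isolated)
Conditions: t-BuCOCl, Et3N, THF, −20 °C; then 4, LiCl, −20 °C → rt
Reagents that add atoms: none
Why: N-acylation of the oxazolidinone through the mixed pivalic anhydride (LiCl/Et3N soft acylation) is a standard entry to arylacetyl imides, the nucleophile attacking the less hindered carbonyl of the anhydride.

Step 3
Reactants: 6 (4R)-4-benzyl-3-{[2-(benzyloxy)-5-bromophenyl]acetyl}-1,3-oxazolidin-2-one; 7 4-(benzyloxy)benzaldehyde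
Product: 9 (4R)-4-benzyl-3-{(2R,3R)-2-[2-(benzyloxy)-5-bromophenyl]-3-[4-(benzyloxy)phenyl]-3-hydroxypropanoyl}-1,3-oxazolidin-2-one, via dibutylboron Z-enolate 8 (not isolated)
Conditions: Bu2BOTf, i-Pr2NEt, CH2Cl2, 0 °C; then 7, −78 → 0 °C; pH 7 buffer, MeOH, H2O2, 0 °C
Reagents that add atoms: none
Why: Evans syn aldol, in which the Z-boron enolate reacts through a Zimmerman–Traxler chair and the benzyl group of the (R)-auxiliary blocks one enolate face, so the carbinol carbon (later C2) should form as R with the ring D carbon (later C3) syn to it, and the adduct can be purified to a single diastereomer.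

Step 4
Reactants: 9 (4R)-4-benzyl-3-{(2R,3R)-2-[2-(benzyloxy)-5-bromophenyl]-3-[4-(benzyloxy)phenyl]-3-hydroxypropanoyl}-1,3-oxazolidin-2-one
Product: 10 (2R,3R)-2-[2-(benzyloxy)-5-bromophenyl]-3-[4-(benzyloxy)phenyl]-3-hydroxy-N-methoxy-N-methylpropanamide
Conditions: MeNH(OMe)·HCl, AlMe3, CH2Cl2, −20 → 0 °C; aq. potassium sodium tartrate
Reagents that add atoms: N,O-dimethylhydroxylamine hydrochloride CNOC.Cl
Why: Aluminium amide transamidation of a β-hydroxy imide (Weinreb amide formation) is assisted by the free hydroxyl, releases the auxiliary and leaves both stereocentres untouched.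

Step 5
Reactants: 10 (2R,3R)-2-[2-(benzyloxy)-5-bromophenyl]-3-[4-(benzyloxy)phenyl]-3-hydroxy-N-methoxy-N-methylpropanamide
Product: 11 (2R,3R)-2-[2-(benzyloxy)-5-bromophenyl]-3-[4-(benzyloxy)phenyl]-N-methoxy-N-methyl-3-[(triethylsilyl)oxy]propanamide
Conditions: TESOTf, 2,6-lutidine, CH2Cl2, −78 °C
Reagents that add atoms: triethylsilyl triflate CC[Si](CC)(CC)OS(=O)(=O)C(F)(F)F
Why: Silyl triflate silylation masks the C2 hydroxyl so that no retro-aldol cleavage can occur in the hydride and organomagnesium steps, and the triethylsilyl group can later be removed beside a tert-butyldimethylsilyl ether.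

Step 6
Reactants: 12 1,3-bis(benzyloxy)-5-bromobenzene
Product: 13 1,5-bis(benzyloxy)-3-bromo-2-iodobenzene
Conditions: NIS, CF3CO2H (cat.), MeCN, rt, dark
Reagents that add atoms: N-iodosuccinimide O=C1CCC(=O)N1I
Why: Electrophilic aromatic iodination of a 1-halo-3,5-dialkoxybenzene goes ortho to the halogen and para to one ether, the site between the two ethers being the more hindered, as in the known halogenations and formylations of this arene class.

Step 7
Reactants: 11 (2R,3R)-2-[2-(benzyloxy)-5-bromophenyl]-3-[4-(benzyloxy)phenyl]-N-methoxy-N-methyl-3-[(triethylsilyl)oxy]propanamide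
Product: 14 (2R,3R)-2-[2-(benzyloxy)-5-bromophenyl]-3-[4-(benzyloxy)phenyl]-3-[(triethylsilyl)oxy]propanal
Conditions: i-Bu2AlH, THF, −78 °C; aq. potassium sodium tartrate; used crude
Reagents that add atoms: none
Why: Hydride reduction of a Weinreb amide stops at the chelated hemiaminal and gives the aldehyde (the later C4) on work-up, and the crude aldehyde is used at once because α-aryl aldehydes epimerise on standing.

Step 8
Reactants: 13 1,5-bis(benzyloxy)-3-bromo-2-iodobenzene; 14 (2R,3R)-2-[2-(benzyloxy)-5-bromophenyl]-3-[4-(benzyloxy)phenyl]-3-[(triethylsilyl)oxy]propanal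
Product: 16 (1RS,2S,3R)-1-[2,4-bis(benzyloxy)-6-bromophenyl]-2-[2-(benzyloxy)-5-bromophenyl]-3-[4-(benzyloxy)phenyl]-3-[(triethylsilyl)oxy]propan-1-ol, via arylmagnesium chloride 15 (not isolated)
Conditions: 13, i-PrMgCl·LiCl, THF, −40 °C; then 14, −40 → −20 °C; aq. NH4Cl at −20 °C
Reagents that add atoms: none
Why: Iodine–magnesium exchange is selective for the carbon–iodine bond over both carbon–bromine bonds, and the ortho-bromoarylmagnesium chloride then adds to the aldehyde in a Grignard 1,2-addition that forms C4–C4a, the new C4 carbinol arising as an epimer mixture that needs no control because C4 is oxidised later.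

Step 9
Reactants: 16 (1RS,2S,3R)-1-[2,4-bis(benzyloxy)-6-bromophenyl]-2-[2-(benzyloxy)-5-bromophenyl]-3-[4-(benzyloxy)phenyl]-3-[(triethylsilyl)oxy]propan-1-ol
Product: 17 (1RS,2R,3R)-1-[2,4-bis(benzyloxy)-6-bromophenyl]-2-[2-(benzyloxy)-5-bromophenyl]-3-[4-(benzyloxy)phenyl]-1-[(tert-butyldimethylsilyl)oxy]-3-[(triethylsilyl)oxy]propane
Conditions: TBSOTf, 2,6-lutidine, CH2Cl2, 0 °C → rt
Reagents that add atoms: tert-butyldimethylsilyl triflate CC(C)(C)[Si](C)(C)OS(=O)(=O)C(F)(F)F
Why: Silyl triflate with a hindered pyridine base is the standard silylation for a congested secondary benzylic alcohol and puts the robust silyl ether on C4 that has to survive base, copper and palladium.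

Step 10
Reactants: 17 (1RS,2R,3R)-1-[2,4-bis(benzyloxy)-6-bromophenyl]-2-[2-(benzyloxy)-5-bromophenyl]-3-[4-(benzyloxy)phenyl]-1-[(tert-butyldimethylsilyl)oxy]-3-[(triethylsilyl)oxy]propane
Product: 18 (1R,2R,3RS)-3-[2,4-bis(benzyloxy)-6-bromophenyl]-2-[2-(benzyloxy)-5-bromophenyl]-1-[4-(benzyloxy)phenyl]-3-[(tert-butyldimethylsilyl)oxy]propan-1-ol
Conditions: HF·pyridine, pyridine, THF, 0 °C
Reagents that add atoms: none
Why: Selective desilylation, since buffered fluoride cleaves a triethylsilyl ether far faster than the hindered tert-butyldimethylsilyl ether and avoids protic acid at the p-alkoxybenzylic C2 carbinol.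

Step 11
Reactants: 18 (1R,2R,3RS)-3-[2,4-bis(benzyloxy)-6-bromophenyl]-2-[2-(benzyloxy)-5-bromophenyl]-1-[4-(benzyloxy)phenyl]-3-[(tert-butyldimethylsilyl)oxy]propan-1-ol
Product: 19 (2R,3R,4RS)-5,7-bis(benzyloxy)-2-[4-(benzyloxy)phenyl]-3-[2-(benzyloxy)-5-bromophenyl]-4-[(tert-butyldimethylsilyl)oxy]chroman (2,3-cis)
Conditions: CuI (20 mol %), 3,4,7,8-tetramethyl-1,10-phenanthroline (40 mol %), Cs2CO3, toluene, 110 °C, argon
Reagents that add atoms: none
Why: Cs2CO3 deprotonates the C2 carbinol, the alkoxide binds monovalent copper, the metal inserts into the neighbouring ring A carbon–bromine bond and the aryl(alkoxo)copper species (formally trivalent copper) reductively eliminates to forge O1–C8a. The closest known reaction type is the Ullmann-type intramolecular O-arylation of 1-aryl-3-(2-haloaryl)propan-1-ols to 2-arylchromans. Ring C closes as a six-membered ring by attack of the chain oxygen on the ring A ipso carbon, formally a 6-exo closure at a trigonal carbon. No stereocentre is created: C2 keeps its R configuration because only O–H and C–Br bonds are broken, and C3 and C4 are spectators. The step needs arylation at ring A only and an intact C2; the ring D bromide cannot be reached by the tethered alkoxide and intermolecular coupling of a secondary alkoxide with an aryl bromide is far slower, while the silyl ether at C4 means there is no ketone, so retro-aldol cleavage, enolisation and ring opening are all unavailable under the basic conditions.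

Step 12
Reactants: 20 1-(2,4-dihydroxyphenyl)ethan-1-one (2',4'-dihydroxyacetophenone)
Product: 21 1-[2,4-bis(benzyloxy)phenyl]ethan-1-one
Conditions: BnBr, K2CO3, KI (cat.), DMF, 80 °C
Reagents that add atoms: benzyl bromide BrCc1ccccc1
Why: Williamson etherification, with heating so that the hydrogen-bonded ortho hydroxyl is benzylated as well.

Step 13
Reactants: 21 1-[2,4-bis(benzyloxy)phenyl]ethan-1-one
Product: 22 1-[2,4-bis(benzyloxy)phenyl]prop-2-en-1-one
Conditions: (CH2O)n, i-Pr2NH·CF3CO2H, CF3CO2H (cat.), THF, reflux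
Reagents that add atoms: paraformaldehyde (as formaldehyde) C=O
Why: Mannich-type α-methylenation of an aryl methyl ketone (aminomethylation, then β-elimination of the amine) gives the aryl vinyl ketone in one operation, to be used freshly prepared.

Step 14
Reactants: 19 (2R,3R,4RS)-5,7-bis(benzyloxy)-2-[4-(benzyloxy)phenyl]-3-[2-(benzyloxy)-5-bromophenyl]-4-[(tert-butyldimethylsilyl)oxy]chroman; 22 1-[2,4-bis(benzyloxy)phenyl]prop-2-en-1-one
Product: 23 (2E)-1-[2,4-bis(benzyloxy)phenyl]-3-{4-(benzyloxy)-3-[(2R,3R,4RS)-5,7-bis(benzyloxy)-2-[4-(benzyloxy)phenyl]-4-[(tert-butyldimethylsilyl)oxy]-3,4-dihydro-2H-chromen-3-yl]phenyl}prop-2-en-1-one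
Conditions: Pd(OAc)2 (5 mol %), [(t-Bu)3PH]BF4 (10 mol %), Cy2NMe, 1,4-dioxane, 80 °C
Reagents that add atoms: none
Why: Mizoroki–Heck coupling, in which zerovalent palladium inserts into the ring D carbon–bromine bond, the enone inserts syn and β-hydride elimination gives the E enone, run at the silyloxychroman stage where the molecule has no base-labile stereocentre.

Step 15
Reactants: 23 (2E)-1-[2,4-bis(benzyloxy)phenyl]-3-{4-(benzyloxy)-3-[(2R,3R,4RS)-5,7-bis(benzyloxy)-2-[4-(benzyloxy)phenyl]-4-[(tert-butyldimethylsilyl)oxy]-3,4-dihydro-2H-chromen-3-yl]phenyl}prop-2-en-1-one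
Product: 24 (2E)-1-[2,4-bis(benzyloxy)phenyl]-3-{4-(benzyloxy)-3-[(2R,3S,4RS)-5,7-bis(benzyloxy)-2-[4-(benzyloxy)phenyl]-4-hydroxy-3,4-dihydro-2H-chromen-3-yl]phenyl}prop-2-en-1-one (2,3-cis; the C3 descriptor changes by priority only)
Conditions: TBAF, AcOH, THF, rt → 40 °C
Reagents that add atoms: none
Why: Fluoride desilylation frees the C4 hydroxyl, and the acetic acid buffer keeps the medium from becoming basic enough to harm the enone.

Step 16
Reactants: 24 (2E)-1-[2,4-bis(benzyloxy)phenyl]-3-{4-(benzyloxy)-3-[(2R,3S,4RS)-5,7-bis(benzyloxy)-2-[4-(benzyloxy)phenyl]-4-hydroxy-3,4-dihydro-2H-chromen-3-yl]phenyl}prop-2-en-1-one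
Product: 25 (2R,3R)-5,7-bis(benzyloxy)-2-[4-(benzyloxy)phenyl]-3-{2-(benzyloxy)-5-[(1E)-3-[2,4-bis(benzyloxy)phenyl]-3-oxoprop-1-en-1-yl]phenyl}-2,3-dihydro-4H-chromen-4-one (2,3-cis)
Conditions: Dess–Martin periodinane, CH2Cl2, 0 °C → rt
Reagents that add atoms: none
Why: Dess–Martin oxidation turns both C4 epimers of the benzylic alcohol into the one chromanone under non-basic conditions, so ring C cannot open when the ketone first appears.

Step 17
Reactants: 25 (2R,3R)-5,7-bis(benzyloxy)-2-[4-(benzyloxy)phenyl]-3-{2-(benzyloxy)-5-[(1E)-3-[2,4-bis(benzyloxy)phenyl]-3-oxoprop-1-en-1-yl]phenyl}-2,3-dihydro-4H-chromen-4-one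
Product: 26 (2R,3S)-5,7-bis(benzyloxy)-2-[4-(benzyloxy)phenyl]-3-{2-(benzyloxy)-5-[(1E)-3-[2,4-bis(benzyloxy)phenyl]-3-oxoprop-1-en-1-yl]phenyl}-2,3-dihydro-4H-chromen-4-one (2,3-trans)
Conditions: p-TsOH·H2O (cat.), CHCl3, 40 °C
Reagents that add atoms: none
Why: Acid-catalysed keto–enol equilibration at C3, which is alpha to the C4 ketone and benzylic, should convert the cis isomer into the preferred 2,3-trans isomer with both aryl groups equatorial, so C3 (S) is set by thermodynamic control from the fixed C2 centre while the absence of base keeps the retro-oxa-Michael opening of ring C shut.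

Step 18
Reactants: 26 (2R,3S)-5,7-bis(benzyloxy)-2-[4-(benzyloxy)phenyl]-3-{2-(benzyloxy)-5-[(1E)-3-[2,4-bis(benzyloxy)phenyl]-3-oxoprop-1-en-1-yl]phenyl}-2,3-dihydro-4H-chromen-4-one
Product: 27 (2R,3S)-5,7-dihydroxy-3-{2-hydroxy-5-[(1E)-3-(2,4-dihydroxyphenyl)-3-oxoprop-1-en-1-yl]phenyl}-2-(4-hydroxyphenyl)-2,3-dihydro-4H-chromen-4-one
Conditions: BCl3, C6HMe5, CH2Cl2, −78 °C; then MeOH, −78 °C; pH 6 phosphate buffer
Reagents that add atoms: none
Why: Lewis acid debenzylation with pentamethylbenzene as a non-basic benzyl cation scavenger cleaves all six aryl benzyl ethers at low temperature without reducing the enone (which rules out hydrogenolysis) and without C-benzylation of the electron-rich ring A, and the cold, buffered quench avoids long exposure of the free phenolic chromanone to acid or base.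

**Compound list**

1 | (5-bromo-2-hydroxyphenyl)acetic acid | OC(=O)Cc1cc(Br)ccc1O | starting material
2 | benzyl [2-(benzyloxy)-5-bromophenyl]acetate | O=C(Cc1cc(Br)ccc1OCc1ccccc1)OCc1ccccc1 | intermediate
3 | [2-(benzyloxy)-5-bromophenyl]acetic acid | OC(=O)Cc1cc(Br)ccc1OCc1ccccc1 | intermediate
4 | (4R)-4-benzyl-1,3-oxazolidin-2-one | O=C1N[C@H](Cc2ccccc2)CO1 | starting material
5 | [2-(benzyloxy)-5-bromophenyl]acetic pivalic anhydride | CC(C)(C)C(=O)OC(=O)Cc1cc(Br)ccc1OCc1ccccc1 | intermediate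
6 | (4R)-4-benzyl-3-{[2-(benzyloxy)-5-bromophenyl]acetyl}-1,3-oxazolidin-2-one | O=C(Cc1cc(Br)ccc1OCc1ccccc1)N1[C@H](Cc2ccccc2)COC1=O | intermediate
7 | 4-(benzyloxy)benzaldehyde | O=Cc1ccc(OCc2ccccc2)cc1 | starting material
8 | (Z)-dibutylboron enolate of 6 | CCCCB(CCCC)O/C(=C\c1cc(Br)ccc1OCc1ccccc1)N1[C@H](Cc2ccccc2)COC1=O | intermediate
9 | (4R)-4-benzyl-3-{(2R,3R)-2-[2-(benzyloxy)-5-bromophenyl]-3-[4-(benzyloxy)phenyl]-3-hydroxypropanoyl}-1,3-oxazolidin-2-one | O=C([C@H](c1cc(Br)ccc1OCc1ccccc1)[C@@H](O)c1ccc(OCc2ccccc2)cc1)N1[C@H](Cc2ccccc2)COC1=O | intermediate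
10 | (2R,3R)-2-[2-(benzyloxy)-5-bromophenyl]-3-[4-(benzyloxy)phenyl]-3-hydroxy-N-methoxy-N-methylpropanamide | CON(C)C(=O)[C@H](c1cc(Br)ccc1OCc1ccccc1)[C@@H](O)c1ccc(OCc2ccccc2)cc1 | intermediate
11 | (2R,3R)-2-[2-(benzyloxy)-5-bromophenyl]-3-[4-(benzyloxy)phenyl]-N-methoxy-N-methyl-3-[(triethylsilyl)oxy]propanamide | CON(C)C(=O)[C@H](c1cc(Br)ccc1OCc1ccccc1)[C@@H](O[Si](CC)(CC)CC)c1ccc(OCc2ccccc2)cc1 | intermediate
12 | 1,3-bis(benzyloxy)-5-bromobenzene | Brc1cc(OCc2ccccc2)cc(OCc2ccccc2)c1 | starting material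
13 | 1,5-bis(benzyloxy)-3-bromo-2-iodobenzene | Brc1cc(OCc2ccccc2)cc(OCc2ccccc2)c1I | intermediate
14 | (2R,3R)-2-[2-(benzyloxy)-5-bromophenyl]-3-[4-(benzyloxy)phenyl]-3-[(triethylsilyl)oxy]propanal | O=C[C@H](c1cc(Br)ccc1OCc1ccccc1)[C@@H](O[Si](CC)(CC)CC)c1ccc(OCc2ccccc2)cc1 | intermediate
15 | [2,4-bis(benzyloxy)-6-bromophenyl]magnesium chloride | Cl[Mg]c1c(Br)cc(OCc2ccccc2)cc1OCc1ccccc1 | intermediate
16 | (1RS,2S,3R)-1-[2,4-bis(benzyloxy)-6-bromophenyl]-2-[2-(benzyloxy)-5-bromophenyl]-3-[4-(benzyloxy)phenyl]-3-[(triethylsilyl)oxy]propan-1-ol (C1 epimers) | OC(c1c(Br)cc(OCc2ccccc2)cc1OCc1ccccc1)[C@H](c1cc(Br)ccc1OCc1ccccc1)[C@@H](O[Si](CC)(CC)CC)c1ccc(OCc2ccccc2)cc1 | intermediate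
17 | (1RS,2R,3R)-1-[2,4-bis(benzyloxy)-6-bromophenyl]-2-[2-(benzyloxy)-5-bromophenyl]-3-[4-(benzyloxy)phenyl]-1-[(tert-butyldimethylsilyl)oxy]-3-[(triethylsilyl)oxy]propane (C1 epimers) | CC(C)(C)[Si](C)(C)OC(c1c(Br)cc(OCc2ccccc2)cc1OCc1ccccc1)[C@H](c1cc(Br)ccc1OCc1ccccc1)[C@@H](O[Si](CC)(CC)CC)c1ccc(OCc2ccccc2)cc1 | intermediate
18 | (1R,2R,3RS)-3-[2,4-bis(benzyloxy)-6-bromophenyl]-2-[2-(benzyloxy)-5-bromophenyl]-1-[4-(benzyloxy)phenyl]-3-[(tert-butyldimethylsilyl)oxy]propan-1-ol (C3 epimers) | CC(C)(C)[Si](C)(C)OC(c1c(Br)cc(OCc2ccccc2)cc1OCc1ccccc1)[C@H](c1cc(Br)ccc1OCc1ccccc1)[C@@H](O)c1ccc(OCc2ccccc2)cc1 | intermediate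
19 | (2R,3R,4RS)-5,7-bis(benzyloxy)-2-[4-(benzyloxy)phenyl]-3-[2-(benzyloxy)-5-bromophenyl]-4-[(tert-butyldimethylsilyl)oxy]chroman (2,3-cis, C4 epimers) | CC(C)(C)[Si](C)(C)OC1c2c(OCc3ccccc3)cc(OCc3ccccc3)cc2O[C@@H](c2ccc(OCc3ccccc3)cc2)[C@H]1c1cc(Br)ccc1OCc1ccccc1 | intermediate
20 | 1-(2,4-dihydroxyphenyl)ethan-1-one | CC(=O)c1ccc(O)cc1O | starting material
21 | 1-[2,4-bis(benzyloxy)phenyl]ethan-1-one | CC(=O)c1ccc(OCc2ccccc2)cc1OCc1ccccc1 | intermediate
22 | 1-[2,4-bis(benzyloxy)phenyl]prop-2-en-1-one | C=CC(=O)c1ccc(OCc2ccccc2)cc1OCc1ccccc1 | intermediate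
23 | (2E)-1-[2,4-bis(benzyloxy)phenyl]-3-{4-(benzyloxy)-3-[(2R,3R,4RS)-5,7-bis(benzyloxy)-2-[4-(benzyloxy)phenyl]-4-[(tert-butyldimethylsilyl)oxy]-3,4-dihydro-2H-chromen-3-yl]phenyl}prop-2-en-1-one | CC(C)(C)[Si](C)(C)OC1c2c(OCc3ccccc3)cc(OCc3ccccc3)cc2O[C@@H](c2ccc(OCc3ccccc3)cc2)[C@H]1c1cc(/C=C/C(=O)c2ccc(OCc3ccccc3)cc2OCc2ccccc2)ccc1OCc1ccccc1 | intermediate
24 | (2E)-1-[2,4-bis(benzyloxy)phenyl]-3-{4-(benzyloxy)-3-[(2R,3S,4RS)-5,7-bis(benzyloxy)-2-[4-(benzyloxy)phenyl]-4-hydroxy-3,4-dihydro-2H-chromen-3-yl]phenyl}prop-2-en-1-one (2,3-cis) | OC1c2c(OCc3ccccc3)cc(OCc3ccccc3)cc2O[C@@H](c2ccc(OCc3ccccc3)cc2)[C@H]1c1cc(/C=C/C(=O)c2ccc(OCc3ccccc3)cc2OCc2ccccc2)ccc1OCc1ccccc1 | intermediate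
25 | (2R,3R)-5,7-bis(benzyloxy)-2-[4-(benzyloxy)phenyl]-3-{2-(benzyloxy)-5-[(1E)-3-[2,4-bis(benzyloxy)phenyl]-3-oxoprop-1-en-1-yl]phenyl}-2,3-dihydro-4H-chromen-4-one (2,3-cis) | O=C1c2c(OCc3ccccc3)cc(OCc3ccccc3)cc2O[C@@H](c2ccc(OCc3ccccc3)cc2)[C@H]1c1cc(/C=C/C(=O)c2ccc(OCc3ccccc3)cc2OCc2ccccc2)ccc1OCc1ccccc1 | intermediate
26 | (2R,3S)-5,7-bis(benzyloxy)-2-[4-(benzyloxy)phenyl]-3-{2-(benzyloxy)-5-[(1E)-3-[2,4-bis(benzyloxy)phenyl]-3-oxoprop-1-en-1-yl]phenyl}-2,3-dihydro-4H-chromen-4-one (2,3-trans) | O=C1c2c(OCc3ccccc3)cc(OCc3ccccc3)cc2O[C@@H](c2ccc(OCc3ccccc3)cc2)[C@@H]1c1cc(/C=C/C(=O)c2ccc(OCc3ccccc3)cc2OCc2ccccc2)ccc1OCc1ccccc1 | intermediate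
27 | (2R,3S)-5,7-dihydroxy-3-{2-hydroxy-5-[(1E)-3-(2,4-dihydroxyphenyl)-3-oxoprop-1-en-1-yl]phenyl}-2-(4-hydroxyphenyl)-2,3-dihydro-4H-chromen-4-one | O=C(/C=C/c1ccc(O)c([C@@H]2C(=O)c3c(O)cc(O)cc3O[C@H]2c2ccc(O)cc2)c1)c1ccc(O)cc1O | target

**Step count and risks**

Total step count: 18. Longest linear sequence: 15 steps (steps 1–5, 7–11 and 14–18, from acid 1).

Step 8. The hindered arylmagnesium reagent 15 may act as a base towards the α-aryl aldehyde 14, so that enolisation and loss of the β-silyloxy group compete with addition. The fallback leaves the aldehyde oxidation level: it sets out from Weinreb amide 11, which is acylated by 15 (THF, −20 → 0 °C) through a magnesium chelate that can neither enolise nor eliminate, to give the aryl ketone (2R,3R)-1-[2,4-bis(benzyloxy)-6-bromophenyl]-2-[2-(benzyloxy)-5-bromophenyl]-3-[4-(benzyloxy)phenyl]-3-[(triethylsilyl)oxy]propan-1-one F1. Reduction of F1 with i-Bu2AlH (CH2Cl2, −78 °C) gives the C4 carbinol as an epimer mixture and rejoins the route at 16.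

Step 11. Insertion of copper into the electron-rich, ortho-substituted ring A carbon–bromine bond may be slow enough for the copper alkoxide to lose a β-hydride (oxidation of the C2 carbinol with reduction of the arene), or for the silyl group to wander from the C4 oxygen to the C2 oxygen. The fallback changes the leaving group. From 18, an aromatic Finkelstein exchange (CuI, NaI, trans-N,N'-dimethylcyclohexane-1,2-diamine, 1,4-dioxane, 110 °C, no base) converts both aryl bromides into iodides and gives (1R,2R,3RS)-3-[2,4-bis(benzyloxy)-6-iodophenyl]-2-[2-(benzyloxy)-5-iodophenyl]-1-[4-(benzyloxy)phenyl]-3-[(tert-butyldimethylsilyl)oxy]propan-1-ol F2. The ring A iodide of F2 should cyclise with the same CuI/phenanthroline/Cs2CO3 system at about 80 °C to (2R,3R,4RS)-5,7-bis(benzyloxy)-2-[4-(benzyloxy)phenyl]-3-[2-(benzyloxy)-5-iodophenyl]-4-[(tert-butyldimethylsilyl)oxy]chroman F3. Heck coupling of the ring D iodide of F3 with 22, under milder conditions than the bromide needs, comes back to the route at 23.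

Step 14. Polymerisation or base-induced decay of the aryl vinyl ketone 22 may outrun oxidative addition into the electron-rich ring D bromide. The fallback builds the enone by condensation instead of coupling. From 19, bromine–lithium exchange (t-BuLi, THF, −78 °C) and formylation with DMF give 4-(benzyloxy)-3-{(2R,3R,4RS)-5,7-bis(benzyloxy)-2-[4-(benzyloxy)phenyl]-4-[(tert-butyldimethylsilyl)oxy]chroman-3-yl}benzaldehyde F4. Claisen–Schmidt condensation of F4 with acetophenone 21 (KOH, EtOH/THF, rt) is harmless at this stage because the silyloxychroman has no acidic stereocentre, and it returns to the route at 23 with the E enone.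

Further compounds
F1 | step 8 | (2R,3R)-1-[2,4-bis(benzyloxy)-6-bromophenyl]-2-[2-(benzyloxy)-5-bromophenyl]-3-[4-(benzyloxy)phenyl]-3-[(triethylsilyl)oxy]propan-1-one | O=C(c1c(Br)cc(OCc2ccccc2)cc1OCc1ccccc1)[C@H](c1cc(Br)ccc1OCc1ccccc1)[C@@H](O[Si](CC)(CC)CC)c1ccc(OCc2ccccc2)cc1
F2 | step 11 | (1R,2R,3RS)-3-[2,4-bis(benzyloxy)-6-iodophenyl]-2-[2-(benzyloxy)-5-iodophenyl]-1-[4-(benzyloxy)phenyl]-3-[(tert-butyldimethylsilyl)oxy]propan-1-ol | CC(C)(C)[Si](C)(C)OC(c1c(I)cc(OCc2ccccc2)cc1OCc1ccccc1)[C@H](c1cc(I)ccc1OCc1ccccc1)[C@@H](O)c1ccc(OCc2ccccc2)cc1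
F3 | step 11 | (2R,3R,4RS)-5,7-bis(benzyloxy)-2-[4-(benzyloxy)phenyl]-3-[2-(benzyloxy)-5-iodophenyl]-4-[(tert-butyldimethylsilyl)oxy]chroman | CC(C)(C)[Si](C)(C)OC1c2c(OCc3ccccc3)cc(OCc3ccccc3)cc2O[C@@H](c2ccc(OCc3ccccc3)cc2)[C@H]1c1cc(I)ccc1OCc1ccccc1
F4 | step 14 | 4-(benzyloxy)-3-{(2R,3R,4RS)-5,7-bis(benzyloxy)-2-[4-(benzyloxy)phenyl]-4-[(tert-butyldimethylsilyl)oxy]chroman-3-yl}benzaldehyde | CC(C)(C)[Si](C)(C)OC1c2c(OCc3ccccc3)cc(OCc3ccccc3)cc2O[C@@H](c2ccc(OCc3ccccc3)cc2)[C@H]1c1cc(C=O)ccc1OCc1ccccc1
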